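(The runs come from a simulation for an exercise; scatter was added.)

At 0.394 h⁻¹ the average chain of the delta run was growing between 4.00 h and 10.0 h, and the eta run, charged with more pre-initiator, managed 0.324 h⁻¹. I called this the mean chain growth: the fraction of the free monomer charged that entered chains per hour, times the charge of free monomer over the charge of pre-initiator.

| flask | free monomer | pre-initiator | remark | time |
|---|---|---|---|---|
| delta | 0.050 M | 1.8 mM | run made earlier |  |
| eta | 0.050 M | 2.8 mM | run made earlier |  |
| ash | 0.050 M | 2.5 mM |  | 20 h |
| maple | 0.050 M | 1.2 mM |  | 20 h |

| run | time / h | monomer in chains / % |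
|---|---|---|
| delta | 0.833 | 0.9 |
| delta | 1.33 | 1.6 |
| delta | 2.00 | 3.4 |
| delta | 3.00 | 4.5 |
| delta | 4.00 | 5.1 |
| delta | 6.00 | 9.8 |
| delta | 10.0 | 13.6 |
| eta | 0.833 | 0.4 |
| eta | 1.33 | 2.7 |
| eta | 2.00 | 4.3 |
| eta | 3.00 | 6.7 |
| eta | 4.00 | 8.6 |
| eta | 6.00 | 14.0 |
| eta | 10.0 | 19.5 |

(standard deviation of a reading: 0.5 percentage points)

- which of the two ends with the longer chains by the average number of monomer units in a chain (chains begun, living or dead) ("neither" if they lie within 10%) (ash / maple / neither)
- average number of monomer units in a chain (chains begun, living or dead) at the end, ash
- average number of monomer units in a chain (chains begun, living or dead) at the end, maple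

- the average divides the monomer in chains by the number of chains begun, living and dead together
- the numbers in the tables scatter by 0.5 percentage points (one standard deviation)
- the earlier runs do not show the number of chains; that part of a forecast is a guess

I read the runs as a ladder. On the fastest rung, at 0.833 h, the readings of 0.9% and 0.4% stood near the scatter of 0.5 percentage points, so they could not tell me how long start-up took. On the next rung, over hours, chains took up monomer at a nearly steady mean. The slowest rung was the bend: the eta run's growth over its first 4.00 h was 0.384 h⁻¹, faster than its later mean, so a straight mean carried forward would read high.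

The runs showed no count of chains, so I guessed one chain per pre-initiator charged. That gave lengths at 10.0 h of 3.78 for delta and 3.48 for eta. Straight lines in the charge gave a mean chain growth of 0.345 h⁻¹ for ash and 0.435 h⁻¹ for maple. Carried to 20 h, these gave 7.02 for ash and 8.31 for maple, a factor of 1.18. I committed to maple, with both levels high.

The forecast differed: neither, with 5.8 for ash and 6.3 for maple. Its ground: “So the rate is first order in pre-initiator.”

The flask gave maple, with 5.27 for ash and 7.23 for maple.

    free monomer + initiator → living end + monomer in chains (k = 0.0225 L mol⁻¹ s⁻¹)
    free monomer + living end → monomer in chains + living end, rate k2*[living end]*[free monomer] (k = 0.00669 L mol⁻¹ s⁻¹)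
    monomer in chains + living end → free monomer + living end, rate k3*[living end] as long as [monomer in chains] is above zero (k = 1.77 × 10⁻⁴ s⁻¹)
    living end + monomer in chains → dead end (k = 0.00110 L mol⁻¹ s⁻¹)
    pre-initiator → initiator (k = 9.88 × 10⁻⁵ s⁻¹)

From 10.0 h to 20.0 h maple's mean chain growth was 0.298 h⁻¹, less than the 0.435 h⁻¹ I carried. At 20.0 h maple made monomer in chains 1.47 times as fast as it used it, each step taken net, and the step back to free monomer (depropagation) used it at 19 times the rate of the step to dead end. Maple read at 72.0 h stood at a length of 10.8, a mean chain growth since 20.0 h of 0.0677 h⁻¹.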